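**Plan**

1. Retrosynthetic cuts, in order: (a) the C2–C3 bond of the 2,3-dihydrobenzofuran, with the C3 hydroxymethyl carried as an ester; (b) the bond from lactone C3 to the ring A benzylic carbon; (c) the carbinol–CH bond of the open diol arm; (d) the lactone, back to a Stobbe half-ester.
2. Enabling feature: C2 bears both O1 and an electron-rich aryl ring. In the ring-opened form it is the CH2 of an aryl 4-alkoxybenzyl ether on ring B, which also protects that phenol. Its C–H bonds are benzylic and alpha to oxygen, and lie 1,5 to C3, which sits on C3a ortho to C7a–O1 and can be made a rhodium carbene carbon.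
3. Forward order: ring A arm by anti-aldol (steps 1–8); lactone ring by Stobbe condensation, asymmetric hydrogenation and reduction–lactonisation (9–12); trans-alkylation joins the halves (13); arylacetate and diazo group go onto ring B (14–16); the dihydrofuran ring closes last (17) and is then trimmed (18–22).
4. Stereochemistry: both carbons of the open arm from the oxazolidinone auxiliary; lactone C4 from the Rh–DuPhos hydrogenation; lactone C3 from alkylation anti to the C4 substituent; dihydrobenzofuran C2 from the chiral dirhodium catalyst, C3 from base equilibration to the trans ester.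
5. Helpers: a 2-(trimethylsilyl)ethyl ester as carbene acceptor (cleaved by fluoride, the acid then reduced by borane beside the lactone); an acetonide and benzyl ethers, removed at the end with acid before hydrogenolysis so that the open arm cannot cyclise.

Key step: step 17

Assumption: the senses of induction of the auxiliary (step 5), the DuPhos ligand (step 11) and the dirhodium carboxylate (step 17) are assigned by analogy with the usual behaviour of these controllers; each exists in both mirror-image forms, so a reversed sense would be met by the antipodal controller without changing the route.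

Shorthand in names: ArG = 4-(benzyloxy)-3-methoxyphenyl; ArG-CH2 = 4-(benzyloxy)-3-methoxybenzyl.

**Route**

Step 1
Reactants: 1 methyl 3-bromo-4-hydroxy-5-methoxybenzoate
Product: 2 methyl 4-(benzyloxy)-3-bromo-5-methoxybenzoate
Conditions: BnBr, K2CO3, DMF, 60 °C
Reagents that add atoms: benzyl bromide, BrCc1ccccc1
Why: Williamson etherification of the acidic phenol should proceed cleanly and protects the ring A phenol until the last step.

Step 2
Reactants: 2 methyl 4-(benzyloxy)-3-bromo-5-methoxybenzoate; 3 (2-tert-butoxy-2-oxoethyl)zinc bromide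
Product: 4 tert-butyl 2-[2-(benzyloxy)-3-methoxy-5-(methoxycarbonyl)phenyl]acetate
Conditions: Pd(dba)2 (2 mol%), P(tBu)3 (2 mol%), THF, rt
Reagents that add atoms: none
Why: Palladium-catalysed arylation of a Reformatsky reagent (Negishi-type coupling of a zinc ester enolate) tolerates the methyl ester and installs the two carbons that become the aryl-bearing carbon and the CH2OH of the open arm.

Step 3
Reactants: 4 tert-butyl 2-[2-(benzyloxy)-3-methoxy-5-(methoxycarbonyl)phenyl]acetate
Product: 5 2-[2-(benzyloxy)-3-methoxy-5-(methoxycarbonyl)phenyl]acetic acid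
Conditions: TFA, CH2Cl2, 0 °C → rt
Reagents that add atoms: none
Why: Acidolysis of the tert-butyl ester should leave the methyl ester and the aryl benzyl ether intact.

Step 4
Reactants: 5 2-[2-(benzyloxy)-3-methoxy-5-(methoxycarbonyl)phenyl]acetic acid; 6 (S)-4-benzyl-2-oxazolidinone
Product: 8 (S)-4-benzyl-3-{2-[2-(benzyloxy)-3-methoxy-5-(methoxycarbonyl)phenyl]acetyl}oxazolidin-2-one, via mixed pivalic anhydride 7 (not isolated)
Conditions: tBuCOCl, Et3N, THF, −20 °C; then LiCl, 6, −20 °C → rt
Reagents that add atoms: none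
Why: Mixed-anhydride N-acylation of the oxazolidinone (LiCl-assisted) is the standard way to load an arylacetic acid onto this auxiliary.

Step 5
Reactants: 8 (S)-4-benzyl-3-{2-[2-(benzyloxy)-3-methoxy-5-(methoxycarbonyl)phenyl]acetyl}oxazolidin-2-one; 9 4-(benzyloxy)-3-methoxybenzaldehyde
Product: 10 (S)-4-benzyl-3-[(2R,3S)-2-[2-(benzyloxy)-3-methoxy-5-(methoxycarbonyl)phenyl]-3-(ArG)-3-(trimethylsilyloxy)propanoyl]oxazolidin-2-one
Conditions: MgCl2 (20 mol%), Et3N, Me3SiCl, EtOAc, rt
Reagents that add atoms: chlorotrimethylsilane, C[Si](C)(C)Cl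
Why: In this magnesium halide-catalysed direct anti-aldol of an N-acyloxazolidinone, soft enolisation should give the chelated Z-enolate, which the non-enolisable aldehyde attacks on the face away from the auxiliary benzyl group (fixing the aryl-bearing carbon) with the carbinol oxygen anti to the aryl group, while O-silylation turns the catalyst over and blocks retro-aldol.

Step 6
Reactants: 10 (S)-4-benzyl-3-[(2R,3S)-2-[2-(benzyloxy)-3-methoxy-5-(methoxycarbonyl)phenyl]-3-(ArG)-3-(trimethylsilyloxy)propanoyl]oxazolidin-2-one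
Product: 12 (1S,2S)-1-(ArG)-2-[2-(benzyloxy)-5-(hydroxymethyl)-3-methoxyphenyl]propane-1,3-diol, via trimethylsilyl ether diol 11 (not isolated)
Conditions: LiBH4, MeOH (2 equiv), THF, 0 → 40 °C; then aq. citric acid, rt
Reagents that add atoms: none
Why: Borohydride reduction should cleave the imide reductively and reduce the benzoate ester in one operation, the silyl ether shielding the aldol from retro-cleavage until it is hydrolysed on work-up, with no stereocentre touched.

Step 7
Reactants: 12 (1S,2S)-1-(ArG)-2-[2-(benzyloxy)-5-(hydroxymethyl)-3-methoxyphenyl]propane-1,3-diol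
Product: 13 {4-(benzyloxy)-3-[(4S,5S)-4-(ArG)-2,2-dimethyl-1,3-dioxan-5-yl]-5-methoxyphenyl}methanol
Conditions: Me2C(OMe)2, PPTS (cat.), CH2Cl2, rt
Reagents that add atoms: 2,2-dimethoxypropane, COC(C)(C)OC
Why: Thermodynamic acetonide formation should engage only the 1,3-diol (six-membered ring with both aryl groups equatorial) and leave the lone benzylic primary alcohol free.

Step 8
Reactants: 13 {4-(benzyloxy)-3-[(4S,5S)-4-(ArG)-2,2-dimethyl-1,3-dioxan-5-yl]-5-methoxyphenyl}methanol
Product: 14 (4S,5S)-5-[2-(benzyloxy)-5-(bromomethyl)-3-methoxyphenyl]-4-(ArG)-2,2-dimethyl-1,3-dioxane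
Conditions: CBr4, PPh3, CH2Cl2, 0 °C
Reagents that add atoms: tetrabromomethane, BrC(Br)(Br)Br
Why: The Appel reaction converts the benzylic alcohol to the bromide under near-neutral conditions that the acetonide should survive.

Step 9
Reactants: 15 5-bromovanillin (3-bromo-4-hydroxy-5-methoxybenzaldehyde); 16 [4-(benzyloxy)-3-methoxyphenyl]methanol
Product: 17 3-bromo-4-[(ArG-CH2)oxy]-5-methoxybenzaldehyde
Conditions: PPh3, DIAD, THF, 0 °C → rt
Reagents that add atoms: none
Why: Mitsunobu etherification of the acidic phenol with the primary benzylic alcohol installs the ether that protects ring B now and later supplies C2 and its aryl ring.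

Step 10
Reactants: 17 3-bromo-4-[(ArG-CH2)oxy]-5-methoxybenzaldehyde; 18 dimethyl succinate
Product: 19 (E)-4-{3-bromo-4-[(ArG-CH2)oxy]-5-methoxyphenyl}-3-(methoxycarbonyl)but-3-enoic acid
Conditions: NaOMe, MeOH, reflux; then aq. HCl
Reagents that add atoms: none
Why: The Stobbe condensation should deliver the E half-ester through the paraconate intermediate and its ring-opening elimination.

Step 11
Reactants: 19 (E)-4-{3-bromo-4-[(ArG-CH2)oxy]-5-methoxyphenyl}-3-(methoxycarbonyl)but-3-enoic acid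
Product: 20 (R)-4-{3-bromo-4-[(ArG-CH2)oxy]-5-methoxyphenyl}-3-(methoxycarbonyl)butanoic acid
Conditions: H2 (5 bar), [Rh(cod)((S,S)-Et-DuPhos)]BF4 (1 mol%), NaOMe (10 mol%), MeOH, rt
Reagents that add atoms: none
Why: Carboxylate-directed asymmetric hydrogenation of an itaconate-type half-ester with a cationic rhodium bisphospholane catalyst should set the future lactone C4 as R, the homogeneous catalyst sparing the aryl bromide and the benzylic ethers.

Step 12
Reactants: 20 (R)-4-{3-bromo-4-[(ArG-CH2)oxy]-5-methoxyphenyl}-3-(methoxycarbonyl)butanoic acid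
Product: 22 (R)-4-{3-bromo-4-[(ArG-CH2)oxy]-5-methoxybenzyl}dihydrofuran-2(3H)-one, via hydroxy acid 21 (not isolated)
Conditions: KOH (1 equiv), EtOH, 0 °C; CaCl2, NaBH4, EtOH, −10 °C → rt; then 2 M HCl, rt
Reagents that add atoms: none
Why: Calcium borohydride should reduce the ester while the carboxylate is inert, and brief acidification then closes the gamma-lactone, placing the benzyl group at C4.

Step 13
Reactants: 22 (R)-4-{3-bromo-4-[(ArG-CH2)oxy]-5-methoxybenzyl}dihydrofuran-2(3H)-one; 14 (4S,5S)-5-[2-(benzyloxy)-5-(bromomethyl)-3-methoxyphenyl]-4-(ArG)-2,2-dimethyl-1,3-dioxane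
Product: 23 (3R,4R)-3-{4-(benzyloxy)-3-[(4S,5S)-4-(ArG)-2,2-dimethyl-1,3-dioxan-5-yl]-5-methoxybenzyl}-4-{3-bromo-4-[(ArG-CH2)oxy]-5-methoxybenzyl}dihydrofuran-2(3H)-one
Conditions: LiN(SiMe3)2, THF, −78 °C; then 14, −78 → −40 °C
Reagents that add atoms: none
Why: Alkylation of the lithium enolate of a 4-substituted butyrolactone occurs anti to the C4 benzyl group, so the 3,4-trans (3R,4R) lactone should result by substrate control.

Step 14
Reactants: 24 bromoacetyl bromide; 25 2-(trimethylsilyl)ethanol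
Product: 26 2-(trimethylsilyl)ethyl bromoacetate
Conditions: pyridine, CH2Cl2, 0 °C
Reagents that add atoms: none
Why: Simple acylation of the alcohol by the acid bromide gives the fluoride-labile bromoacetate.

Step 15
Reactants: 23 the trans lactone aryl bromide; 26 2-(trimethylsilyl)ethyl bromoacetate
Product: 28 2-(trimethylsilyl)ethyl arylacetate (23 with the bromine replaced by CH2CO2CH2CH2SiMe3), via zinc ester enolate 27 (not isolated)
Conditions: Zn dust (Me3SiCl-activated), THF, rt; then 23, Pd(dba)2 (5 mol%), P(tBu)3 (5 mol%), THF, rt → 50 °C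
Reagents that add atoms: none
Why: The Reformatsky reagent is too weakly basic to enolise the lactone, and its palladium-catalysed coupling with the only aryl bromide in the molecule should place the acetate on C3a.

Step 16
Reactants: 28 the 2-(trimethylsilyl)ethyl arylacetate
Product: 29 2-(trimethylsilyl)ethyl aryl diazoacetate (28 with ArCH2 turned into ArC(=N2))
Conditions: 4-acetamidobenzenesulfonyl azide, DBU, MeCN, 0 °C → rt
Reagents that add atoms: 4-acetamidobenzenesulfonyl azide, CC(=O)Nc1ccc(cc1)S(=O)(=O)N=[N+]=[N-]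
Why: Regitz diazo transfer should act only at the arylacetate CH2, the one position that DBU can deprotonate.

Step 17
Reactants: 29 the aryl diazoacetate
Product: 30 2-(trimethylsilyl)ethyl (2S,3R)-cis-2-(ArG)-7-methoxy-2,3-dihydrobenzofuran-3-carboxylate carrying at C5 the CH2 of the (3R,4R)-lactone of 23 (ring A arm unchanged)
Conditions: Rh2(R-PTTL)4 (2 mol%; PTTL = N-phthaloyl-tert-leucinate), toluene, −60 °C
Reagents that add atoms: none
Why: The dirhodium carboxylate should expel N2 from the donor/acceptor diazo ester to give a rhodium carbene at C3, which inserts into a C–H bond of the O1–CH2–ArG ether through a concerted, hydride-transfer-like three-centre transition state, forming the C2–C3 bond. The closest known reaction type is the enantioselective intramolecular 1,5 C–H insertion of 2-(benzyloxy)aryl diazoacetates to cis-2-aryl-2,3-dihydrobenzofuran-3-carboxylates. The furan ring closes as a 1,5-insertion in which C3, C3a, C7a, O1 and C2 are already linked, the only five-membered option open to the carbene. C2 is set by the chiral carboxylate ligands, which choose one of the two diastereotopic benzylic hydrogens and replace it with retention; C3 arises cis kinetically and is corrected in step 18. The step needs site selectivity over aromatic addition, ester-chain insertion and intermolecular paths, secured by the doubly activated C–H bond, the ortho tether and low temperature. It also needs catalyst-controlled facial selectivity, because the four existing stereocentres are too remote to bias C2.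

Step 18
Reactants: 30 the cis (2S,3R) ester
Product: 31 the trans (2S,3S) ester (C3 epimer of 30)
Conditions: DBU, toluene, 50 °C
Reagents that add atoms: none
Why: Reversible enolisation at C3 and reprotonation should give the thermodynamically favoured 2,3-trans ester, C2 staying intact because expulsion of the O1 aryloxide from the enolate would be a disfavoured reverse 5-endo process.

Step 19
Reactants: 31 the trans (2S,3S) ester
Product: 32 (2S,3S)-trans-dihydrobenzofuran-3-carboxylic acid (31 with CO2H in place of the silylethyl ester)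
Conditions: Bu4NF, THF, 0 °C → rt; then 0.5 M HCl
Reagents that add atoms: none
Why: Fluoride-induced fragmentation of the 2-(trimethylsilyl)ethyl ester frees the acid without touching the lactone, acetonide or benzyl ethers.

Step 20
Reactants: 32 the carboxylic acid
Product: 33 (2S,3R)-3-(hydroxymethyl) compound (32 with CH2OH in place of CO2H)
Conditions: BH3·THF, THF, −10 → 0 °C; then aq. NH4Cl
Reagents that add atoms: none
Why: Borane reduces a carboxylic acid through its acyloxyborane far faster than it reduces a lactone, so the C3 hydroxymethyl group should form chemoselectively.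

Step 21
Reactants: 33 the acetonide-protected alcohol
Product: 34 tri-O-benzyl ether of the target (33 with the acetonide replaced by the free (1S,2S)-1,3-diol)
Conditions: AcOH–THF–H2O (3:1:1), 40 °C
Reagents that add atoms: none
Why: Mild aqueous acid hydrolyses the acetonide through its tertiary oxocarbenium ion, and because all three phenols are still benzylated the benzylic carbinol cannot cyclise onto the ring A oxygen.

Step 22
Reactants: 34 the tri-O-benzyl ether
Product: 35 CNP0186558.2 (target)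
Conditions: H2 (1 atm), Pd/C (10%), EtOAc–MeOH, rt
Reagents that add atoms: none
Why: Neutral hydrogenolysis should remove the three aryl benzyl ethers faster than it attacks the benzylic carbinol or the C2–O1 bond, so no stereocentre is affected.

**Compound list**

1 | methyl 3-bromo-4-hydroxy-5-methoxybenzoate | COC(=O)c1cc(Br)c(O)c(OC)c1 | starting material
2 | methyl 4-(benzyloxy)-3-bromo-5-methoxybenzoate | COC(=O)c1cc(Br)c(OCc2ccccc2)c(OC)c1 | intermediate
3 | (2-tert-butoxy-2-oxoethyl)zinc bromide | CC(C)(C)OC(=O)C[Zn]Br | starting material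
4 | tert-butyl 2-[2-(benzyloxy)-3-methoxy-5-(methoxycarbonyl)phenyl]acetate | COC(=O)c1cc(CC(=O)OC(C)(C)C)c(OCc2ccccc2)c(OC)c1 | intermediate
5 | 2-[2-(benzyloxy)-3-methoxy-5-(methoxycarbonyl)phenyl]acetic acid | COC(=O)c1cc(CC(=O)O)c(OCc2ccccc2)c(OC)c1 | intermediate
6 | (S)-4-benzyl-2-oxazolidinone | O=C1N[C@@H](Cc2ccccc2)CO1 | starting material
7 | mixed pivalic anhydride of 5 | COC(=O)c1cc(CC(=O)OC(=O)C(C)(C)C)c(OCc2ccccc2)c(OC)c1 | intermediate
8 | (S)-4-benzyl-3-{2-[2-(benzyloxy)-3-methoxy-5-(methoxycarbonyl)phenyl]acetyl}oxazolidin-2-one | COC(=O)c1cc(CC(=O)N2[C@@H](Cc3ccccc3)COC2=O)c(OCc2ccccc2)c(OC)c1 | intermediate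
9 | 4-(benzyloxy)-3-methoxybenzaldehyde | COc1cc(C=O)ccc1OCc1ccccc1 | starting material
10 | (S)-4-benzyl-3-[(2R,3S)-2-[2-(benzyloxy)-3-methoxy-5-(methoxycarbonyl)phenyl]-3-(ArG)-3-(trimethylsilyloxy)propanoyl]oxazolidin-2-one | COc1cc([C@@H](O[Si](C)(C)C)[C@H](C(=O)N2[C@@H](Cc3ccccc3)COC2=O)c2cc(C(=O)OC)cc(OC)c2OCc2ccccc2)ccc1OCc1ccccc1 | intermediate
11 | (2S,3S)-2-[2-(benzyloxy)-5-(hydroxymethyl)-3-methoxyphenyl]-3-(ArG)-3-(trimethylsilyloxy)propan-1-ol | COc1cc([C@@H](O[Si](C)(C)C)[C@H](CO)c2cc(CO)cc(OC)c2OCc2ccccc2)ccc1OCc1ccccc1 | intermediate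
12 | (1S,2S)-1-(ArG)-2-[2-(benzyloxy)-5-(hydroxymethyl)-3-methoxyphenyl]propane-1,3-diol | COc1cc([C@@H](O)[C@H](CO)c2cc(CO)cc(OC)c2OCc2ccccc2)ccc1OCc1ccccc1 | intermediate
13 | {4-(benzyloxy)-3-[(4S,5S)-4-(ArG)-2,2-dimethyl-1,3-dioxan-5-yl]-5-methoxyphenyl}methanol | COc1cc([C@H]2OC(C)(C)OC[C@@H]2c2cc(CO)cc(OC)c2OCc2ccccc2)ccc1OCc1ccccc1 | intermediate
14 | (4S,5S)-5-[2-(benzyloxy)-5-(bromomethyl)-3-methoxyphenyl]-4-(ArG)-2,2-dimethyl-1,3-dioxane | COc1cc([C@H]2OC(C)(C)OC[C@@H]2c2cc(CBr)cc(OC)c2OCc2ccccc2)ccc1OCc1ccccc1 | intermediate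
15 | 5-bromovanillin | COc1cc(C=O)cc(Br)c1O | starting material
16 | [4-(benzyloxy)-3-methoxyphenyl]methanol | COc1cc(CO)ccc1OCc1ccccc1 | starting material
17 | 3-bromo-4-[(ArG-CH2)oxy]-5-methoxybenzaldehyde | COc1cc(C=O)cc(Br)c1OCc1ccc(OCc2ccccc2)c(OC)c1 | intermediate
18 | dimethyl succinate | COC(=O)CCC(=O)OC | starting material
19 | (E)-4-{3-bromo-4-[(ArG-CH2)oxy]-5-methoxyphenyl}-3-(methoxycarbonyl)but-3-enoic acid | COc1cc(/C=C(\CC(=O)O)C(=O)OC)cc(Br)c1OCc1ccc(OCc2ccccc2)c(OC)c1 | intermediate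
20 | (R)-4-{3-bromo-4-[(ArG-CH2)oxy]-5-methoxyphenyl}-3-(methoxycarbonyl)butanoic acid | COc1cc(C[C@H](CC(=O)O)C(=O)OC)cc(Br)c1OCc1ccc(OCc2ccccc2)c(OC)c1 | intermediate
21 | (R)-4-{3-bromo-4-[(ArG-CH2)oxy]-5-methoxyphenyl}-3-(hydroxymethyl)butanoic acid | COc1cc(C[C@H](CC(=O)O)CO)cc(Br)c1OCc1ccc(OCc2ccccc2)c(OC)c1 | intermediate
22 | (R)-4-{3-bromo-4-[(ArG-CH2)oxy]-5-methoxybenzyl}dihydrofuran-2(3H)-one | COc1cc(C[C@H]2COC(=O)C2)cc(Br)c1OCc1ccc(OCc2ccccc2)c(OC)c1 | intermediate
23 | (3R,4R)-3-{4-(benzyloxy)-3-[(4S,5S)-4-(ArG)-2,2-dimethyl-1,3-dioxan-5-yl]-5-methoxybenzyl}-4-{3-bromo-4-[(ArG-CH2)oxy]-5-methoxybenzyl}dihydrofuran-2(3H)-one | COc1cc([C@H]2OC(C)(C)OC[C@@H]2c2cc(C[C@H]3C(=O)OC[C@@H]3Cc3cc(OC)c(OCc4ccc(OCc5ccccc5)c(OC)c4)c(Br)c3)cc(OC)c2OCc2ccccc2)ccc1OCc1ccccc1 | intermediate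
24 | bromoacetyl bromide | BrCC(Br)=O | starting material
25 | 2-(trimethylsilyl)ethanol | C[Si](C)(C)CCO | starting material
26 | 2-(trimethylsilyl)ethyl bromoacetate | C[Si](C)(C)CCOC(=O)CBr | intermediate
27 | {2-oxo-2-[2-(trimethylsilyl)ethoxy]ethyl}zinc bromide | C[Si](C)(C)CCOC(=O)C[Zn]Br | intermediate
28 | 2-(trimethylsilyl)ethyl arylacetate (23 with Br replaced by CH2CO2CH2CH2SiMe3) | COc1cc([C@H]2OC(C)(C)OC[C@@H]2c2cc(C[C@H]3C(=O)OC[C@@H]3Cc3cc(OC)c(OCc4ccc(OCc5ccccc5)c(OC)c4)c(CC(=O)OCC[Si](C)(C)C)c3)cc(OC)c2OCc2ccccc2)ccc1OCc1ccccc1 | intermediate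
29 | 2-(trimethylsilyl)ethyl aryl diazoacetate (28 with ArCH2 turned into ArC(=N2)) | COc1cc([C@H]2OC(C)(C)OC[C@@H]2c2cc(C[C@H]3C(=O)OC[C@@H]3Cc3cc(OC)c(OCc4ccc(OCc5ccccc5)c(OC)c4)c(C(=[N+]=[N-])C(=O)OCC[Si](C)(C)C)c3)cc(OC)c2OCc2ccccc2)ccc1OCc1ccccc1 | intermediate
30 | 2-(trimethylsilyl)ethyl (2S,3R)-cis-2-(ArG)-7-methoxy-2,3-dihydrobenzofuran-3-carboxylate, C5 bearing the CH2 of the (3R,4R)-lactone with its ring A arm | COc1cc([C@H]2OC(C)(C)OC[C@@H]2c2cc(C[C@H]3C(=O)OC[C@@H]3Cc3cc(OC)c4c(c3)[C@@H](C(=O)OCC[Si](C)(C)C)[C@@H](c3ccc(OCc5ccccc5)c(OC)c3)O4)cc(OC)c2OCc2ccccc2)ccc1OCc1ccccc1 | intermediate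
31 | (2S,3S)-trans ester, C3 epimer of 30 | COc1cc([C@H]2OC(C)(C)OC[C@@H]2c2cc(C[C@H]3C(=O)OC[C@@H]3Cc3cc(OC)c4c(c3)[C@H](C(=O)OCC[Si](C)(C)C)[C@@H](c3ccc(OCc5ccccc5)c(OC)c3)O4)cc(OC)c2OCc2ccccc2)ccc1OCc1ccccc1 | intermediate
32 | (2S,3S)-trans-dihydrobenzofuran-3-carboxylic acid (31 with CO2H) | COc1cc([C@H]2OC(C)(C)OC[C@@H]2c2cc(C[C@H]3C(=O)OC[C@@H]3Cc3cc(OC)c4c(c3)[C@H](C(=O)O)[C@@H](c3ccc(OCc5ccccc5)c(OC)c3)O4)cc(OC)c2OCc2ccccc2)ccc1OCc1ccccc1 | intermediate
33 | (2S,3R)-3-(hydroxymethyl) compound (32 with CH2OH) | COc1cc([C@H]2OC(C)(C)OC[C@@H]2c2cc(C[C@H]3C(=O)OC[C@@H]3Cc3cc(OC)c4c(c3)[C@H](CO)[C@@H](c3ccc(OCc5ccccc5)c(OC)c3)O4)cc(OC)c2OCc2ccccc2)ccc1OCc1ccccc1 | intermediate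
34 | tri-O-benzyl ether of the target (free (1S,2S)-1,3-diol on the ring A arm) | COc1cc([C@@H](O)[C@H](CO)c2cc(C[C@H]3C(=O)OC[C@@H]3Cc3cc(OC)c4c(c3)[C@H](CO)[C@@H](c3ccc(OCc5ccccc5)c(OC)c3)O4)cc(OC)c2OCc2ccccc2)ccc1OCc1ccccc1 | intermediate
35 | CNP0186558.2 | COc1cc([C@@H](O)[C@H](CO)c2cc(C[C@H]3C(=O)OC[C@@H]3Cc3cc(OC)c4c(c3)[C@H](CO)[C@@H](c3ccc(O)c(OC)c3)O4)cc(OC)c2O)ccc1O | target

**Count and risks**

Total step count: 22. Longest linear sequence: 17 steps (1–8, 13, 15–22).

Steps most likely to fail: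

1. Step 17. The catalyst may discriminate poorly between the two diastereotopic hydrogens of the ether CH2 on this large, Lewis-basic substrate (poor facial selectivity), or the carbene may be diverted into dimerisation or addition to the electron-rich arenes. The fallback moves stereocontrol from the catalyst to a covalently bound auxiliary. It sets out from 28: Bu4NF in THF would give the free arylacetic acid F1, and carbodiimide esterification (EDC, DMAP) with (S)-2-hydroxy-1-(pyrrolidin-1-yl)propan-1-one would give the lactamide arylacetate F2. Diazo transfer as in step 16 would give the lactamide aryl diazoacetate F3. Insertion with Rh2(DOSP)4 (dirhodium tetrakis[N-(dodecylbenzenesulfonyl)prolinate]) of the handedness required for a matched auxiliary–catalyst pairing should give the trans lactamide ester F4 directly. LiOH in THF–H2O followed by acidification, on which any opened lactone recloses, would return the route at acid 32.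

2. Step 5. With the more acidic arylacetyl imide the anti selectivity may erode, or the adduct may revert (retro-aldol) and epimerise at the aryl-bearing carbon under the amine conditions. The fallback replaces the kinetic anti-aldol by a syn-aldol plus thermodynamic correction. It sets out from acid 5, which would be loaded onto (R)-4-benzyl-2-oxazolidinone as in step 4 to give the antipodal imide F5. The boron-mediated syn-aldol with 9 (Bu2BOTf, iPr2NEt, CH2Cl2, −78 → 0 °C) would give the syn-aldol adduct F6, with the aryl-bearing carbon already correct. LiBH4 reduction would give the syn triol F7. Acetonide formation under equilibrating acid (Me2C(OMe)2, camphorsulfonic acid, CH2Cl2, prolonged) should ionise the 4-alkoxybenzylic C–O bond reversibly and funnel the material to the 4,5-trans dioxane, returning the route at 13.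

3. Step 20. Chemoselectivity may be lost once the acid is consumed, with hydride delivered to the lactone (over-reduction). The fallback activates the acid instead of relying on the electrophilic reductant. It sets out from 32: isobutyl chloroformate and N-methylmorpholine in THF at −15 °C would give the mixed isobutyl carbonic anhydride F8, and NaBH4 in THF–H2O at −15 → 0 °C should reduce only this activated carbonyl, returning the route at 33.

**Further compounds**

F1 | step 17 | arylacetic acid (28 with CO2H in place of the silylethyl ester) | COc1cc([C@H]2OC(C)(C)OC[C@@H]2c2cc(C[C@H]3C(=O)OC[C@@H]3Cc3cc(OC)c(OCc4ccc(OCc5ccccc5)c(OC)c4)c(CC(=O)O)c3)cc(OC)c2OCc2ccccc2)ccc1OCc1ccccc1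
F2 | step 17 | (S)-1-oxo-1-(pyrrolidin-1-yl)propan-2-yl arylacetate (lactamide ester of F1) | COc1cc([C@H]2OC(C)(C)OC[C@@H]2c2cc(C[C@H]3C(=O)OC[C@@H]3Cc3cc(OC)c(OCc4ccc(OCc5ccccc5)c(OC)c4)c(CC(=O)O[C@@H](C)C(=O)N6CCCC6)c3)cc(OC)c2OCc2ccccc2)ccc1OCc1ccccc1
F3 | step 17 | lactamide aryl diazoacetate | COc1cc([C@H]2OC(C)(C)OC[C@@H]2c2cc(C[C@H]3C(=O)OC[C@@H]3Cc3cc(OC)c(OCc4ccc(OCc5ccccc5)c(OC)c4)c(C(=[N+]=[N-])C(=O)O[C@@H](C)C(=O)N6CCCC6)c3)cc(OC)c2OCc2ccccc2)ccc1OCc1ccccc1
F4 | step 17 | (2S,3S)-trans-dihydrobenzofuran lactamide ester | COc1cc([C@H]2OC(C)(C)OC[C@@H]2c2cc(C[C@H]3C(=O)OC[C@@H]3Cc3cc(OC)c4c(c3)[C@H](C(=O)O[C@@H](C)C(=O)N6CCCC6)[C@@H](c3ccc(OCc5ccccc5)c(OC)c3)O4)cc(OC)c2OCc2ccccc2)ccc1OCc1ccccc1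
F5 | step 5 | (R)-4-benzyl-3-{2-[2-(benzyloxy)-3-methoxy-5-(methoxycarbonyl)phenyl]acetyl}oxazolidin-2-one | COC(=O)c1cc(CC(=O)N2[C@H](Cc3ccccc3)COC2=O)c(OCc2ccccc2)c(OC)c1
F6 | step 5 | (R)-4-benzyl-3-[(2R,3R)-2-[2-(benzyloxy)-3-methoxy-5-(methoxycarbonyl)phenyl]-3-(ArG)-3-hydroxypropanoyl]oxazolidin-2-one (syn-aldol) | COc1cc([C@H](O)[C@H](C(=O)N2[C@H](Cc3ccccc3)COC2=O)c2cc(C(=O)OC)cc(OC)c2OCc2ccccc2)ccc1OCc1ccccc1
F7 | step 5 | (1R,2S)-1-(ArG)-2-[2-(benzyloxy)-5-(hydroxymethyl)-3-methoxyphenyl]propane-1,3-diol (syn triol) | COc1cc([C@H](O)[C@H](CO)c2cc(CO)cc(OC)c2OCc2ccccc2)ccc1OCc1ccccc1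
F8 | step 20 | mixed isobutyl carbonic anhydride of 32 | COc1cc([C@H]2OC(C)(C)OC[C@@H]2c2cc(C[C@H]3C(=O)OC[C@@H]3Cc3cc(OC)c4c(c3)[C@H](C(=O)OC(=O)OCC(C)C)[C@@H](c3ccc(OCc5ccccc5)c(OC)c3)O4)cc(OC)c2OCc2ccccc2)ccc1OCc1ccccc1
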